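(The numbers in the tables stem from a simulated flask from invented constants, and the scatter is random.)

Time first: Saturday's flask runs 200 min and Tuesday's 50 min, both under the same held gas, and I want the target at each end.

| flask | starting material | gas | remark | time |
|---|---|---|---|---|
| autumn | 0.027 M | 4.3 mM (held) | run made earlier |  |
| spring | 0.041 M | 4.3 mM (held) | run made earlier |  |
| Saturday's | 0.030 M | 4.3 mM (held) |  | 200 min |
| Tuesday's | 0.020 M | 4.3 mM (held) |  | 50 min |

- autumn (time / min: target / %, starting material / %): 10.0: 4, 91; 20.0: 12, 86; 30.0: 17, 76; 40.0: 20, 69; 50.0: 26, 62
- spring (time / min: target / %, starting material / %): 10.0: 2, 95; 20.0: 10, 87; 30.0: 12, 84; 40.0: 16, 76; 50.0: 22, 67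

(scatter of a reading: 1.5 percentage points)

- the earlier runs were read with a standard deviation of 1.5 percentage points
- at the start none of the gas is in solution
- a reading of starting material is of its free form alone

- the winner by amount of target, in percent of the starting material charged; "neither" if no more than 2 percentage points parts them (Saturday's / Tuesday's / neither)
- how much target is there at the end, in percent of the starting material charged: Saturday's
- how much target is there at the end, in percent of the starting material charged: Tuesday's

At the last readings, target over starting material lost stands at 68.4% in the autumn run and 66.7% in the spring run, both with the scatter of their readings. Pooling these last readings gives the split 67.6%, the share of lost starting material that appears as target, the selectivity to target.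

Loss looks exponential, so the part left is exp(−κt), and target is the split times the part lost. The readings give κ as 0.00956 min⁻¹ in the autumn run and 0.00801 min⁻¹ in the spring run, which is lower at higher loading. Taking κ to fall as a power of loading, I read from these two runs a rough exponent of 0.424. So κ is 0.00914 min⁻¹ for Saturday's and 0.0109 min⁻¹ for Tuesday's, and I commit to 56.7% and 28.3%.

The forecast names Saturday's, with 60% for Saturday's, above mine and called “a long extrapolation”, and 28% for Tuesday's.

The flasks give 47.6% for Saturday's and 29.6% for Tuesday's, so Saturday's wins, but my Saturday's figure stands 9.1 percentage points too high. On the free starting material lost, the split is 68.2% in Tuesday's flask and 60.8% in Saturday's.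

    2 starting material → self-condensation product (k = 3.79 × 10⁻⁵ M⁻¹ s⁻¹)
    starting material + partner ⇌ isomer of the product (K = 480 M⁻¹, k = 0.0375 M⁻¹ s⁻¹)
    gas ⇌ partner, rate k3*(csat - [partner]) (kL = 0.00148 s⁻¹)
    2 partner → homo dimer (k = 0.00439 M⁻¹ s⁻¹)
    starting material + partner ⇌ target (K = 550 M⁻¹, k = 0.0927 M⁻¹ s⁻¹)

In Tuesday's flask at 50.0 min the forward step to target uses partner 2.5 times as fast as the forward step to isomer of the product, a share of the two forward rates of 71.2% beside the split of 67.6%. Both steps run back, and in Saturday's flask target over isomer of the product stands at 1.59 after 200 min and 1.15 after 2000 min, beside the ratio of equilibrium constants, 1.15: kinetic against thermodynamic control. Tuesday's recipe read at 120 min holds 46.8% target, where the split times the part lost gives 49.1%.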